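**Retrosynthetic overview**
1. Kazinol B is traced back, through fluoride desilylation and an aromatic Claisen shift of an O3' 1,1-dimethylallyl group into C2', to an unprenylated, O7-silylated flavan. The prenyl group comes last, so C2' carries no substituent while C2 is being set.
2. Structural feature used: in ring C, C3 and C4 are two plain CH2 groups linking the only stereocentre, C2, to ring-A carbon C4a, and O1 sits on the neighbouring C8a. Ring C is therefore an aryl 1-arylallyl ether whose vinyl terminus only has to be joined to an ortho C–Br carbon (C4–C4a bond).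
3. The O1–C2 bond and the (S) configuration come from a branched-selective iridium-catalysed allylic etherification of a linear chromenylallyl carbonate with a 2-bromo-5-silyloxyphenoxide made from 4-bromoresorcinol.
4. The carbonate comes from 3,4-dihydroxybenzaldehyde by O4' propargylation, thermal chromene formation, MOM protection of O3', olefination, reduction and acylation.
5. Ring order: rings A and B are bought as arenes, the dimethylpyran ring D is closed in step 2, and ring C is closed in step 9.

Key step: step 9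

Numbering: flavan numbering is used (O1, C2, C3, C4, C4a, C5 to C8, C8a for rings C and A; primed numbers for ring B). Ring D is the dimethylpyran ring fused at C4'–C5'.

Assumption: with cinnamyl-type carbonates and O- or N-nucleophiles, the (S,S,S)-phosphoramidite is taken to give the (S)-configured branched product. If a first run shows the opposite sense, the (R,R,R)-ligand is used with no other change.

**Step 1**
Reactants: 1 3,4-dihydroxybenzaldehyde; 2 3-chloro-3-methylbut-1-yne
Product: 3 3-hydroxy-4-[(2-methylbut-3-yn-2-yl)oxy]benzaldehyde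
Conditions: 2 (1.1 equiv), DBU (1.05 equiv), CuCl2·2H2O (1 mol %), MeCN, −5 to 0 °C, N2
Reagents that add atoms: 3-chloro-3-methylbut-1-yne (2), CC(C)(Cl)C#C
Why: Copper-catalysed O-propargylation of a phenol with a tertiary propargylic chloride, in which one equivalent of base ionises only the far more acidic OH para to the formyl group, so the ether should form at O4' and the cold medium keeps it from rearranging.

**Step 2**
Reactants: 3 3-hydroxy-4-[(2-methylbut-3-yn-2-yl)oxy]benzaldehyde
Product: 4 8-hydroxy-2,2-dimethyl-2H-chromene-6-carbaldehyde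
Conditions: PhNEt2, 190 °C
Reagents that add atoms: none
Why: Aromatic propargyl Claisen rearrangement to the only free ortho carbon, followed by enolisation, a 1,5-hydrogen shift and 6π oxa-electrocyclisation, closes ring D in one thermal operation.

**Step 3**
Reactants: 4 8-hydroxy-2,2-dimethyl-2H-chromene-6-carbaldehyde
Product: 5 8-(methoxymethoxy)-2,2-dimethyl-2H-chromene-6-carbaldehyde
Conditions: MOMCl, i-Pr2NEt, CH2Cl2, 0 °C to rt
Reagents that add atoms: chloromethyl methyl ether (MOMCl), COCCl
Why: Williamson-type O-alkylation to the MOM acetal masks O3' with a group that tolerates hydride, aryloxide, borane and aqueous phosphate and can later be removed while the aryl silyl ether stays on.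

**Step 4**
Reactants: 5 8-(methoxymethoxy)-2,2-dimethyl-2H-chromene-6-carbaldehyde; 6 triethyl phosphonoacetate
Product: 7 ethyl (E)-3-[8-(methoxymethoxy)-2,2-dimethyl-2H-chromen-6-yl]prop-2-enoate
Conditions: 6, LiCl, DBU, MeCN, rt
Reagents that add atoms: triethyl phosphonoacetate (6), CCOC(=O)CP(=O)(OCC)OCC
Why: Horner–Wadsworth–Emmons olefination of an aromatic aldehyde with a stabilised phosphonate should give the (E)-cinnamate under thermodynamic control of the addition step.

**Step 5**
Reactants: 7 ethyl (E)-3-[8-(methoxymethoxy)-2,2-dimethyl-2H-chromen-6-yl]prop-2-enoate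
Product: 8 (E)-3-[8-(methoxymethoxy)-2,2-dimethyl-2H-chromen-6-yl]prop-2-en-1-ol
Conditions: i-Bu2AlH (2.3 equiv), CH2Cl2, −78 °C; aq. potassium sodium tartrate
Reagents that add atoms: none
Why: 1,2-Reduction of an α,β-unsaturated ester by i-Bu2AlH gives the allylic alcohol without touching either alkene or the MOM acetal.

**Step 6**
Reactants: 8 (E)-3-[8-(methoxymethoxy)-2,2-dimethyl-2H-chromen-6-yl]prop-2-en-1-ol
Product: 9 (E)-3-[8-(methoxymethoxy)-2,2-dimethyl-2H-chromen-6-yl]prop-2-en-1-yl methyl carbonate
Conditions: ClCO2Me, pyridine, CH2Cl2, 0 °C; chromatography on Et3N-washed silica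
Reagents that add atoms: methyl chloroformate, COC(=O)Cl
Why: O-Acylation of a primary alcohol with a chloroformate installs the leaving group that iridium allylation catalysts ionise best, and the basic medium protects the acid-sensitive electron-rich cinnamyl system.

**Step 7**
Reactants: 10 4-bromoresorcinol
Product: 11 2-bromo-5-(triisopropylsilyloxy)phenol
Conditions: i-Pr3SiCl (1.0 equiv), imidazole, CH2Cl2, 0 °C
Reagents that add atoms: triisopropylsilyl chloride, CC(C)[Si](Cl)(C(C)C)C(C)C
Why: Regioselective silylation, in which the bulky chlorosilane should take the open OH para to bromine (future O7) while the OH ortho to bromine, shielded and engaged in an O–H···Br contact, stays free as the future O1.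

**Step 8**
Reactants: 9 (E)-3-[8-(methoxymethoxy)-2,2-dimethyl-2H-chromen-6-yl]prop-2-en-1-yl methyl carbonate; 11 2-bromo-5-(triisopropylsilyloxy)phenol
Product: 13 (S)-6-{1-[2-bromo-5-(triisopropylsilyloxy)phenoxy]prop-2-en-1-yl}-8-(methoxymethoxy)-2,2-dimethyl-2H-chromene, via lithium aryloxide 12 (not isolated)
Conditions: 11, LiN(SiMe3)2 (1.0 equiv), THF, 0 °C; then 9, [Ir(cod)Cl]2 (2 mol %), (S,S,S)-L (4 mol %, pre-activated with n-PrNH2 at 50 °C, volatiles removed), THF, rt, stopped at full conversion; L = (S)-binaphthol phosphoramidite of bis[(S)-1-phenylethyl]amine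
Reagents that add atoms: none
Why: Iridium-catalysed asymmetric allylic etherification, in which the cyclometalated iridium–phosphoramidite complex ionises the linear carbonate to an allyl complex and the aryloxide attacks anti to the metal at the aryl-bearing terminus, so the branched ether (O1–C2 bond) should form with C2 fixed as S by the ligand.

**Step 9**
Reactants: 13 (S)-6-{1-[2-bromo-5-(triisopropylsilyloxy)phenoxy]prop-2-en-1-yl}-8-(methoxymethoxy)-2,2-dimethyl-2H-chromene
Product: 15 (2S)-2-[8-(methoxymethoxy)-2,2-dimethyl-2H-chromen-6-yl]-7-(triisopropylsilyloxy)chroman, via B-alkyl-9-BBN borane 14 (not isolated)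
Conditions: 9-BBN-H (0.5 M in THF, 1.3 equiv), THF, 0 °C to rt until the vinyl group is consumed; then degassed aq. K3PO4 (3 M, 3 equiv), Pd(dppf)Cl2·CH2Cl2 (5 mol %), THF (diluted to about 0.01 M), 65 °C
Reagents that add atoms: none
Why: 9-BBN-H adds to the monosubstituted vinyl group in the anti-Markovnikov sense and places boron on the terminal carbon (future C4) to give 14, after which zerovalent palladium formed from Pd(dppf)Cl2 inserts into the C4a–Br bond, the base-activated primary alkyl group passes from boron to divalent palladium, and C(sp3)–C(sp2) reductive elimination makes C4–C4a. The closest known reaction type is the hydroboration/intramolecular B-alkyl Suzuki–Miyaura cyclisation of ortho-haloaryl allyl ethers to chromans. Ring C closes through a seven-membered palladacycle (Pd, C4a, C8a, O1, C2, C3, C4) that contracts to the six-membered ring on reductive elimination, a step that the wide bite angle of dppf speeds up relative to β-hydride elimination. No stereocentre is created, since none of the bonds at C2 is broken, and boron sits γ to O1, so β-alkoxy elimination has no path. The step needs hydroboration of the vinyl group in preference to the ring D alkene, which the substrate secures because that alkene is 1,2-disubstituted, conjugated and flanked by the quaternary C(CH3)2 carbon, and full consumption of the vinyl group before palladium is added keeps zerovalent palladium from ionising the allylic ether. Dilution favours ring closure over intermolecular coupling.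

**Step 10**
Reactants: 15 (2S)-2-[8-(methoxymethoxy)-2,2-dimethyl-2H-chromen-6-yl]-7-(triisopropylsilyloxy)chroman
Product: 17 2,2-dimethyl-6-[(2S)-7-(triisopropylsilyloxy)chroman-2-yl]-2H-chromen-8-ol, via trimethylsilyl ether 16 (not isolated)
Conditions: Me3SiOTf (2 equiv), 2,2'-bipyridyl (3 equiv), MeCN, 0 °C to rt; then H2O, rt
Reagents that add atoms: none
Why: Silyl triflate/bipyridyl cleavage of an aromatic MOM ether, which exchanges the acetal for a labile Me3Si ether that water then hydrolyses, runs without free Brønsted acid, so the para-alkoxybenzylic C2–O1 bond (and hence the configuration at C2), ring D and the aryl i-Pr3Si ether should be left alone.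

**Step 11**
Reactants: 17 2,2-dimethyl-6-[(2S)-7-(triisopropylsilyloxy)chroman-2-yl]-2H-chromen-8-ol; 2 3-chloro-3-methylbut-1-yne
Product: 18 (2S)-2-{2,2-dimethyl-8-[(2-methylbut-3-yn-2-yl)oxy]-2H-chromen-6-yl}-7-(triisopropylsilyloxy)chroman
Conditions: 2 (1.5 equiv), DBU (1.6 equiv), CuCl2·2H2O (1 mol %), dry MeCN, 0 °C
Reagents that add atoms: 3-chloro-3-methylbut-1-yne (2), CC(C)(Cl)C#C
Why: The same copper-catalysed O-propargylation as in step 1 etherifies the only free phenol (O3'), and dry, cold conditions keep DBU from attacking the hindered aryl silyl ether.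

**Step 12**
Reactants: 18 (2S)-2-{2,2-dimethyl-8-[(2-methylbut-3-yn-2-yl)oxy]-2H-chromen-6-yl}-7-(triisopropylsilyloxy)chroman
Product: 19 (2S)-2-{2,2-dimethyl-8-[(2-methylbut-3-en-2-yl)oxy]-2H-chromen-6-yl}-7-(triisopropylsilyloxy)chroman
Conditions: H2 (1 atm), Pd/CaCO3 poisoned with Pb(OAc)2, quinoline, EtOAc, rt, stopped after one equivalent of H2
Reagents that add atoms: none
Why: Semi-hydrogenation of a terminal alkyne over poisoned palladium works because the alkyne binds the surface far more strongly than any alkene, so the ring D alkene and the benzylic C2–O1 bond should stay intact.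

**Step 13**
Reactants: 19 (2S)-2-{2,2-dimethyl-8-[(2-methylbut-3-en-2-yl)oxy]-2H-chromen-6-yl}-7-(triisopropylsilyloxy)chroman
Product: 20 2,2-dimethyl-7-(3-methylbut-2-en-1-yl)-6-[(2S)-7-(triisopropylsilyloxy)chroman-2-yl]-2H-chromen-8-ol
Conditions: o-xylene, 130 °C, argon, base-washed glassware
Reagents that add atoms: none
Why: Aromatic Claisen rearrangement, a [3,3] shift that inverts the 1,1-dimethylallyl group to a prenyl group and delivers its CH2 terminus to C2', the only ortho carbon of O3' that bears hydrogen (C4' carries the ring D oxygen), after which tautomerisation restores the phenol under neutral conditions that leave C2 untouched.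

**Step 14**
Reactants: 20 2,2-dimethyl-7-(3-methylbut-2-en-1-yl)-6-[(2S)-7-(triisopropylsilyloxy)chroman-2-yl]-2H-chromen-8-ol
Product: 21 kazinol B, (2S)-2-[8-hydroxy-2,2-dimethyl-7-(3-methylbut-2-en-1-yl)-2H-chromen-6-yl]chroman-7-ol
Conditions: n-Bu4NF, AcOH (1:1), THF, 0 °C
Reagents that add atoms: none
Why: Fluoride-induced desilylation of an aryl silyl ether, buffered with acetic acid, frees O7 without the acid that would cyclise the ortho-prenylphenol and without base strong enough to disturb C2.

**Compound list**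
1 | 3,4-dihydroxybenzaldehyde | O=Cc1ccc(O)c(O)c1 | starting material
2 | 3-chloro-3-methylbut-1-yne | CC(C)(Cl)C#C | starting material
3 | 3-hydroxy-4-[(2-methylbut-3-yn-2-yl)oxy]benzaldehyde | O=Cc1ccc(OC(C)(C)C#C)c(O)c1 | intermediate
4 | 8-hydroxy-2,2-dimethyl-2H-chromene-6-carbaldehyde | O=Cc1cc(O)c2OC(C)(C)C=Cc2c1 | intermediate
5 | 8-(methoxymethoxy)-2,2-dimethyl-2H-chromene-6-carbaldehyde | O=Cc1cc(OCOC)c2OC(C)(C)C=Cc2c1 | intermediate
6 | triethyl phosphonoacetate | CCOC(=O)CP(=O)(OCC)OCC | starting material
7 | ethyl (E)-3-[8-(methoxymethoxy)-2,2-dimethyl-2H-chromen-6-yl]prop-2-enoate | CCOC(=O)/C=C/c1cc(OCOC)c2OC(C)(C)C=Cc2c1 | intermediate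
8 | (E)-3-[8-(methoxymethoxy)-2,2-dimethyl-2H-chromen-6-yl]prop-2-en-1-ol | OC/C=C/c1cc(OCOC)c2OC(C)(C)C=Cc2c1 | intermediate
9 | (E)-3-[8-(methoxymethoxy)-2,2-dimethyl-2H-chromen-6-yl]prop-2-en-1-yl methyl carbonate | COC(=O)OC/C=C/c1cc(OCOC)c2OC(C)(C)C=Cc2c1 | intermediate
10 | 4-bromoresorcinol | Oc1ccc(Br)c(O)c1 | starting material
11 | 2-bromo-5-(triisopropylsilyloxy)phenol | Oc1cc(O[Si](C(C)C)(C(C)C)C(C)C)ccc1Br | intermediate
12 | lithium 2-bromo-5-(triisopropylsilyloxy)phenoxide (not isolated) | [Li+].[O-]c1cc(O[Si](C(C)C)(C(C)C)C(C)C)ccc1Br | intermediate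
13 | (S)-6-{1-[2-bromo-5-(triisopropylsilyloxy)phenoxy]prop-2-en-1-yl}-8-(methoxymethoxy)-2,2-dimethyl-2H-chromene | C=C[C@H](Oc1cc(O[Si](C(C)C)(C(C)C)C(C)C)ccc1Br)c1cc2C=CC(C)(C)Oc2c(OCOC)c1 | intermediate
14 | 9-{(S)-3-[2-bromo-5-(triisopropylsilyloxy)phenoxy]-3-[8-(methoxymethoxy)-2,2-dimethyl-2H-chromen-6-yl]propyl}-9-borabicyclo[3.3.1]nonane (not isolated) | C(C[C@H](Oc1cc(O[Si](C(C)C)(C(C)C)C(C)C)ccc1Br)c1cc2C=CC(C)(C)Oc2c(OCOC)c1)B1C2CCCC1CCC2 | intermediate
15 | (2S)-2-[8-(methoxymethoxy)-2,2-dimethyl-2H-chromen-6-yl]-7-(triisopropylsilyloxy)chroman | COCOc1cc([C@@H]2CCc3ccc(O[Si](C(C)C)(C(C)C)C(C)C)cc3O2)cc2c1OC(C)(C)C=C2 | intermediate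
16 | (2S)-2-[2,2-dimethyl-8-(trimethylsilyloxy)-2H-chromen-6-yl]-7-(triisopropylsilyloxy)chroman (not isolated) | C[Si](C)(C)Oc1cc([C@@H]2CCc3ccc(O[Si](C(C)C)(C(C)C)C(C)C)cc3O2)cc2c1OC(C)(C)C=C2 | intermediate
17 | 2,2-dimethyl-6-[(2S)-7-(triisopropylsilyloxy)chroman-2-yl]-2H-chromen-8-ol | Oc1cc([C@@H]2CCc3ccc(O[Si](C(C)C)(C(C)C)C(C)C)cc3O2)cc2c1OC(C)(C)C=C2 | intermediate
18 | (2S)-2-{2,2-dimethyl-8-[(2-methylbut-3-yn-2-yl)oxy]-2H-chromen-6-yl}-7-(triisopropylsilyloxy)chroman | C#CC(C)(C)Oc1cc([C@@H]2CCc3ccc(O[Si](C(C)C)(C(C)C)C(C)C)cc3O2)cc2c1OC(C)(C)C=C2 | intermediate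
19 | (2S)-2-{2,2-dimethyl-8-[(2-methylbut-3-en-2-yl)oxy]-2H-chromen-6-yl}-7-(triisopropylsilyloxy)chroman | C=CC(C)(C)Oc1cc([C@@H]2CCc3ccc(O[Si](C(C)C)(C(C)C)C(C)C)cc3O2)cc2c1OC(C)(C)C=C2 | intermediate
20 | 2,2-dimethyl-7-(3-methylbut-2-en-1-yl)-6-[(2S)-7-(triisopropylsilyloxy)chroman-2-yl]-2H-chromen-8-ol | CC(C)=CCc1c([C@@H]2CCc3ccc(O[Si](C(C)C)(C(C)C)C(C)C)cc3O2)cc2c(c1O)OC(C)(C)C=C2 | intermediate
21 | kazinol B, (2S)-2-[8-hydroxy-2,2-dimethyl-7-(3-methylbut-2-en-1-yl)-2H-chromen-6-yl]chroman-7-ol | CC(C)=CCc1c([C@@H]2CCc3ccc(O)cc3O2)cc2c(c1O)OC(C)(C)C=C2 | target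

**Step count**
Total steps: 14.
Longest linear sequence: 13 (steps 1 to 6 and 8 to 14, from 1). Step 7 is the side branch.

**Steps most likely to fail**

Step 9.
- Risk: oxidative addition into the electron-rich, ortho-alkoxy C–Br bond may be slow. Protodeboronation, β-hydride elimination or intermolecular coupling could then overtake ring closure, and hot aqueous phosphate may begin to strip the aryl silyl ether.
- Fallback (same C4–C4a bond, organozinc in place of organoboron, no base): the sequence sets out from 13. Hydroboration to 14 as before is followed by oxidation with NaBO3·4H2O to the primary alcohol (S)-3-[2-bromo-5-(triisopropylsilyloxy)phenoxy]-3-[8-(methoxymethoxy)-2,2-dimethyl-2H-chromen-6-yl]propan-1-ol F1. Appel-type iodination (I2, PPh3, imidazole) gives the primary iodide F2. Zinc dust with LiCl in THF inserts only into the C–I bond to give the alkylzinc iodide F3. Pd(OAc)2 with SPhos then closes ring C by intramolecular Negishi coupling, and the route is rejoined at 15.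

Step 8.
- Risk: the electron-rich branched ether can be ionised again by the catalyst, which would erode the enantiomeric purity and drain material to the linear ether. The hindered, weakly nucleophilic ortho-bromo aryloxide may also attack so slowly that carbonate exchange competes.
- Fallback (stereospecific substitution of a resolved branched carbonate in place of enantioselective catalysis): the sequence sets out from 5. CH2=CHMgBr adds to the aldehyde to give the racemic allylic alcohol F4. Candida antarctica lipase B with vinyl acetate leaves the (S)-alcohol F5 while the (R)-enantiomer is converted into the (R)-acetate F6, which is separated. ClCO2Me and pyridine turn F5 into the branched (S)-methyl carbonate F7. RhCl(PPh3)3 modified with P(OMe)3 then couples F7 with the sodium aryloxide F8 (from 11 and NaN(SiMe3)2), with net retention of configuration and of the branched regiochemistry. The route is rejoined at 13.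

Step 13.
- Risk: heterolysis of the tertiary allylic C–O bond with loss of the C5 unit, or migration away from the crowded C2' position next to the chroman-2-yl group, may compete with the [3,3] shift.
- Fallback (direct C-alkylation of a phenoxide in place of the sigmatropic route): the sequence sets out from 17 and bypasses 18 and 19. NaH in toluene gives the sodium phenoxide F9. As a tight ion pair in the non-polar medium it should be alkylated by prenyl bromide (CC(C)=CCBr) at the only free ortho carbon, C2'. Any O-prenyl ether is removed by chromatography. The route is rejoined at 20.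

**Further compounds**
F1 | step 9 | (S)-3-[2-bromo-5-(triisopropylsilyloxy)phenoxy]-3-[8-(methoxymethoxy)-2,2-dimethyl-2H-chromen-6-yl]propan-1-ol | OCC[C@H](Oc1cc(O[Si](C(C)C)(C(C)C)C(C)C)ccc1Br)c1cc2C=CC(C)(C)Oc2c(OCOC)c1
F2 | step 9 | (S)-6-{1-[2-bromo-5-(triisopropylsilyloxy)phenoxy]-3-iodopropyl}-8-(methoxymethoxy)-2,2-dimethyl-2H-chromene | ICC[C@H](Oc1cc(O[Si](C(C)C)(C(C)C)C(C)C)ccc1Br)c1cc2C=CC(C)(C)Oc2c(OCOC)c1
F3 | step 9 | {(S)-3-[2-bromo-5-(triisopropylsilyloxy)phenoxy]-3-[8-(methoxymethoxy)-2,2-dimethyl-2H-chromen-6-yl]propyl}zinc iodide | I[Zn]CC[C@H](Oc1cc(O[Si](C(C)C)(C(C)C)C(C)C)ccc1Br)c1cc2C=CC(C)(C)Oc2c(OCOC)c1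
F4 | step 8 | racemic 1-[8-(methoxymethoxy)-2,2-dimethyl-2H-chromen-6-yl]prop-2-en-1-ol | C=CC(O)c1cc2C=CC(C)(C)Oc2c(OCOC)c1
F5 | step 8 | (S)-1-[8-(methoxymethoxy)-2,2-dimethyl-2H-chromen-6-yl]prop-2-en-1-ol | C=C[C@H](O)c1cc2C=CC(C)(C)Oc2c(OCOC)c1
F6 | step 8 | (R)-1-[8-(methoxymethoxy)-2,2-dimethyl-2H-chromen-6-yl]prop-2-en-1-yl acetate | C=C[C@@H](OC(C)=O)c1cc2C=CC(C)(C)Oc2c(OCOC)c1
F7 | step 8 | (S)-1-[8-(methoxymethoxy)-2,2-dimethyl-2H-chromen-6-yl]prop-2-en-1-yl methyl carbonate | C=C[C@H](OC(=O)OC)c1cc2C=CC(C)(C)Oc2c(OCOC)c1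
F8 | step 8 | sodium 2-bromo-5-(triisopropylsilyloxy)phenoxide | [Na+].[O-]c1cc(O[Si](C(C)C)(C(C)C)C(C)C)ccc1Br
F9 | step 13 | sodium 2,2-dimethyl-6-[(2S)-7-(triisopropylsilyloxy)chroman-2-yl]-2H-chromen-8-olate | [Na+].[O-]c1cc([C@@H]2CCc3ccc(O[Si](C(C)C)(C(C)C)C(C)C)cc3O2)cc2c1OC(C)(C)C=C2
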